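The tetrahydrofuran ring O1–C2–C3–C4–C5 is cut at O1–C2 and C4–C5. Benzylic C2 carries a guaiacyl donor and C4 can temporarily be a malonate carbon, so C2–C3–C4 is a donor–acceptor cyclopropane and O1–C5 is formaldehyde. One Lewis-acid (3+2) annulation makes both bonds, closes the only ring and sets C2 by inversion beside the untouched C3. Its precursor is the cis-2-aryl-3-(silyloxymethyl)cyclopropane-1,1-diester from a (Z)-cinnamyl silyl ether. Afterwards one ester carbon becomes C7′ and the other leaves as CO2 from a spiro-β-lactone, which fixes the E-olefin; C9 acylation and desilylation finish.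

Key step: step 6

Numbering and abbreviations: ring atoms as in the target (O1, C2 aryl-bearing, C3 bearing C9H2O, C4, C5H2; C7′ is the exocyclic carbon on C4); ArT = 3-methoxy-4-(triisopropylsilyloxy)phenyl; TBS = tert-butyldimethylsilyl; TIPS = triisopropylsilyl.
Assumption: in step 5 the sense of induction is fixed by the choice of ligand antipode, and the antipode that delivers the (S,S)-cyclopropane is used.

Step 1
Reactants: 1 4-bromo-2-methoxyphenol
Product: 2 (4-bromo-2-methoxyphenoxy)triisopropylsilane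
Conditions: TIPSCl (1.1 equiv), imidazole (2.2 equiv), DMF, rt
Reagents that add atoms: triisopropylsilyl chloride, CC(C)[Si](Cl)(C(C)C)C(C)C
Why: Imidazole-promoted O-silylation of a phenol is routine, and the bulky TIPS ether is chosen because it should survive the later organolithium, Lewis-acid and tin hydroxide steps yet fall to fluoride at the end.

Step 2
Reactants: 2 (4-bromo-2-methoxyphenoxy)triisopropylsilane; 3 tert-butyldimethyl(prop-2-yn-1-yloxy)silane
Product: 4 tert-butyldimethyl{[3-(ArT)prop-2-yn-1-yl]oxy}silane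
Conditions: PdCl2(PhCN)2 (3 mol %), P(t-Bu)3·HBF4 (6 mol %), CuI (2 mol %), i-Pr2NH, dioxane, rt to 40 °C
Reagents that add atoms: none
Why: Sonogashira coupling of the aryl bromide with the terminal alkyne under Pd/Cu catalysis with a bulky electron-rich phosphine tolerates both silyl ethers and brings in C3 and C9 with the oxygen already masked as a non-participating TBS ether.

Step 3
Reactants: 4 tert-butyldimethyl{[3-(ArT)prop-2-yn-1-yl]oxy}silane
Product: 5 tert-butyldimethyl{[(2Z)-3-(ArT)prop-2-en-1-yl]oxy}silane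
Conditions: H2 (1 atm), Lindlar catalyst, quinoline, EtOAc, rt
Reagents that add atoms: none
Why: Lindlar semihydrogenation delivers H2 syn on the lead-poisoned palladium surface while quinoline holds back over-reduction, so the (Z)-alkene needed for a cis-cyclopropane should form.

Step 4
Reactants: 6 dimethyl malonate
Product: 7 dimethyl 2-(phenyl-λ3-iodanylidene)malonate
Conditions: PhI(OAc)2, KOH, MeCN, 0 °C
Reagents that add atoms: (diacetoxyiodo)benzene, CC(=O)OI(OC(C)=O)c1ccccc1
Why: Ligand exchange of the malonate anion at iodine(III) gives the stabilised phenyliodonium ylide, a carbene-transfer reagent that avoids dimethyl diazomalonate and is the established partner of copper bisoxazoline catalysts.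

Step 5
Reactants: 5 tert-butyldimethyl{[(2Z)-3-(ArT)prop-2-en-1-yl]oxy}silane; 7 dimethyl 2-(phenyl-λ3-iodanylidene)malonate
Product: 8 dimethyl (2S,3S)-2-(ArT)-3-(TBSO-methyl)cyclopropane-1,1-dicarboxylate
Conditions: Cu(MeCN)4PF6 (5 mol %), chiral side-arm bis(oxazoline) ligand (6 mol %), 4 Å MS, toluene, −20 °C
Reagents that add atoms: none
Why: Copper(I)/bisoxazoline-catalysed asymmetric cyclopropanation transfers the malonate carbene from the ylide to the electron-rich (Z)-styrene in a concerted, stereospecific addition that keeps aryl and CH2OTBS cis, while the chiral ligand selects the alkene face and so sets both ring CH centres as S.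

Step 6
Reactants: 8 dimethyl (2S,3S)-2-(ArT)-3-(TBSO-methyl)cyclopropane-1,1-dicarboxylate; 9 formaldehyde
Product: 10 dimethyl (2R,3S)-2-(ArT)-3-(TBSO-methyl)tetrahydrofuran-4,4-dicarboxylate
Conditions: Sn(OTf)2 (10 mol %), 2,6-di-tert-butyl-4-methylpyridine (10 mol %), monomeric CH2O (gas from (CH2O)n cracked at 160 °C, N2 stream, excess), 4 Å MS, CH2Cl2, −30 → 0 °C
Reagents that add atoms: none
Why: Tin(II) chelates the geminal diester and polarises the C2–C4 bond of 8, the formaldehyde oxygen attacks benzylic C2 from the rear in an SN2-like opening of the tight ion pair (O1–C2), and the tin malonate enolate then adds to the O-alkylated formaldehyde carbon (C4–C5). The closest known reaction type is the Lewis-acid-catalysed formal (3+2) annulation of aryl donor–acceptor cyclopropane-1,1-diesters with aldehydes. The one ring closes in a 5-(enolexo)-endo-trig attack of the enolate on the oxocarbenium ion, a mode that is easy for such cations and is driven by release of ring strain. C2 is the only new stereocentre and is under substrate control: inversion turns the cis aryl/CH2OTBS pair into the 2,3-trans pair (2R), while C3 (S) is carried through because it never ionises. The step needs cleavage of C2–C4 and not C3–C4, which only the guaiacyl donor on C2 can support, and capture before the cis-cyclopropane epimerises at C2, which low temperature, a steady excess of monomeric formaldehyde, a proton scavenger and a bulky non-participating silyl ether on C9 should favour. Should some ionisation occur, only C2 is at stake, and the 2,3-trans ether is also expected to be the more stable epimer, so kinetic and thermodynamic control point the same way.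

Step 7
Reactants: 10 dimethyl (2R,3S)-2-(ArT)-3-(TBSO-methyl)tetrahydrofuran-4,4-dicarboxylate; 2 (4-bromo-2-methoxyphenoxy)triisopropylsilane
Product: 12 methyl (2R,3S,4S)-2-(ArT)-4-(ArT-carbonyl)-3-(TBSO-methyl)tetrahydrofuran-4-carboxylate, via aryllithium 11 (not isolated)
Conditions: 2 (1.1 equiv), n-BuLi (1.1 equiv), THF, −78 °C; then 10 in THF, −78 °C; AcOH quench at −78 °C
Reagents that add atoms: none
Why: Bromine–lithium exchange followed by nucleophilic acyl substitution on one ester of the 2,2-disubstituted malonate should stop at the ketone because the chelated tetrahedral alkoxide persists at −78 °C and the hindered, non-enolisable, donor-deactivated aryl ketone is slow to add a second aryllithium; the ester trans to C9 is the more accessible one, and the C4 epimer would converge with 12 in steps 8–10 because C4 ends as an sp2 carbon.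

Step 8
Reactants: 12 methyl (2R,3S,4S)-2-(ArT)-4-(ArT-carbonyl)-3-(TBSO-methyl)tetrahydrofuran-4-carboxylate
Product: 13 methyl (2R,3S,4S)-2-(ArT)-4-[(S)-hydroxy(ArT)methyl]-3-(TBSO-methyl)tetrahydrofuran-4-carboxylate
Conditions: Zn(BH4)2, Et2O, −20 °C
Reagents that add atoms: none
Why: Chelation-controlled (Cram-chelate) reduction with zinc borohydride holds the ketone oxygen syn to the ester carbonyl and should deliver hydride past the unsubstituted C5H2 side instead of the substituted C3 side, which sets C7′ as S with its hydrogen on the C5 side and its aryl on the C3 side of the O7′–C7′–C4–CO2Me plane.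

Step 9
Reactants: 13 methyl (2R,3S,4S)-2-(ArT)-4-[(S)-hydroxy(ArT)methyl]-3-(TBSO-methyl)tetrahydrofuran-4-carboxylate
Product: 14 (2R,3S,4S)-2-(ArT)-4-[(S)-hydroxy(ArT)methyl]-3-(TBSO-methyl)tetrahydrofuran-4-carboxylic acid
Conditions: Me3SnOH (8 equiv), 1,2-dichloroethane, 80 °C; then 0.1 M HCl work-up at 0 °C
Reagents that add atoms: trimethyltin hydroxide, C[Sn](C)(C)O
Why: Trimethyltin hydroxide cleaves the methyl ester by a mild tin-carboxylate pathway assisted by the neighbouring hydroxyl, which avoids the retro-aldol cleavage and aryl silyl ether loss that hydroxide would risk and leaves both stereocentres of the aldol unit untouched.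

Step 10
Reactants: 14 (2R,3S,4S)-2-(ArT)-4-[(S)-hydroxy(ArT)methyl]-3-(TBSO-methyl)tetrahydrofuran-4-carboxylic acid
Product: 16 (2R,3S,4E)-2-(ArT)-4-(ArT-methylidene)-3-(TBSO-methyl)tetrahydrofuran, via spiro-β-lactone 15 (not isolated)
Conditions: PhSO2Cl (2 equiv), pyridine, 0 °C; then 60 °C
Reagents that add atoms: none
Why: Carboxyl activation with benzenesulfonyl chloride closes the β-lactone with retention at C7′, and thermal [2+2] cycloreversion then loses CO2 in a stereospecific syn fashion from a ring that holds the C7′–O and C4–CO bonds coplanar, so the aryl on the C3 side of the four-membered ring should end syn to C3 and the olefin should be E.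

Step 11
Reactants: 16 (2R,3S,4E)-2-(ArT)-4-(ArT-methylidene)-3-(TBSO-methyl)tetrahydrofuran
Product: 17 [(2R,3S,4E)-2-(ArT)-4-(ArT-methylidene)tetrahydrofuran-3-yl]methanol
Conditions: PPTS (0.2 equiv), MeOH/CH2Cl2, rt
Reagents that add atoms: none
Why: Acid-catalysed methanolysis with PPTS removes the primary alkyl TBS ether much faster than the aryl TIPS ethers, and the acid is too weak to protonate the styrene or ionise the benzylic ether at C2.

Step 12
Reactants: 18 4-hydroxybenzoic acid
Product: 20 4-(tert-butyldimethylsilyloxy)benzoic acid, via silyl ester 19 (not isolated)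
Conditions: TBSCl (2.3 equiv), imidazole, DMF, rt; then K2CO3, MeOH/THF/H2O, rt, short
Reagents that add atoms: tert-butyldimethylsilyl chloride, CC(C)(C)[Si](C)(C)Cl
Why: Bis-silylation followed by brief carbonate methanolysis exploits the far higher lability of the silyl ester over the aryl silyl ether and gives the phenol-protected acid, so that only the carboxyl group can acylate in the next step.

Step 13
Reactants: 17 [(2R,3S,4E)-2-(ArT)-4-(ArT-methylidene)tetrahydrofuran-3-yl]methanol; 20 4-(tert-butyldimethylsilyloxy)benzoic acid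
Product: 21 [(2R,3S,4E)-2-(ArT)-4-(ArT-methylidene)tetrahydrofuran-3-yl]methyl 4-(tert-butyldimethylsilyloxy)benzoate
Conditions: EDC·HCl (1.5 equiv), DMAP (0.2 equiv), CH2Cl2, rt
Reagents that add atoms: none
Why: Steglich esterification with a carbodiimide and DMAP acylates the primary C9 hydroxyl under neutral conditions that leave the olefin geometry, the benzylic ether and all silyl ethers alone.

Step 14
Reactants: 21 [(2R,3S,4E)-2-(ArT)-4-(ArT-methylidene)tetrahydrofuran-3-yl]methyl 4-(tert-butyldimethylsilyloxy)benzoate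
Product: 22 agastenol
Conditions: TBAF (3.5 equiv), AcOH (4 equiv), THF, 0 °C
Reagents that add atoms: none
Why: Fluoride cleaves the three aryl silyl ethers rapidly because phenoxides are good leaving groups from silicon, and buffering with acetic acid should keep the medium from saponifying the C9 benzoate or isomerising the olefin.

Compound list
1 | 4-bromo-2-methoxyphenol | COc1cc(Br)ccc1O | starting material
2 | (4-bromo-2-methoxyphenoxy)triisopropylsilane | COc1cc(Br)ccc1O[Si](C(C)C)(C(C)C)C(C)C | intermediate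
3 | tert-butyldimethyl(prop-2-yn-1-yloxy)silane | C#CCO[Si](C)(C)C(C)(C)C | starting material
4 | tert-butyldimethyl{[3-(ArT)prop-2-yn-1-yl]oxy}silane | COc1cc(C#CCO[Si](C)(C)C(C)(C)C)ccc1O[Si](C(C)C)(C(C)C)C(C)C | intermediate
5 | tert-butyldimethyl{[(2Z)-3-(ArT)prop-2-en-1-yl]oxy}silane | COc1cc(/C=C\CO[Si](C)(C)C(C)(C)C)ccc1O[Si](C(C)C)(C(C)C)C(C)C | intermediate
6 | dimethyl malonate | COC(=O)CC(=O)OC | starting material
7 | dimethyl 2-(phenyl-λ3-iodanylidene)malonate (iodonium ylide) | COC(=O)[C-](C(=O)OC)[I+]c1ccccc1 | intermediate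
8 | dimethyl (2S,3S)-2-(ArT)-3-(TBSO-methyl)cyclopropane-1,1-dicarboxylate (aryl and CH2OTBS cis) | COC(=O)C1(C(=O)OC)[C@H](c2ccc(O[Si](C(C)C)(C(C)C)C(C)C)c(OC)c2)[C@@H]1CO[Si](C)(C)C(C)(C)C | intermediate
9 | formaldehyde (monomer, supplied as paraformaldehyde) | C=O | starting material
10 | dimethyl (2R,3S)-2-(ArT)-3-(TBSO-methyl)tetrahydrofuran-4,4-dicarboxylate (2,3-trans) | COC(=O)C1(C(=O)OC)CO[C@@H](c2ccc(O[Si](C(C)C)(C(C)C)C(C)C)c(OC)c2)[C@@H]1CO[Si](C)(C)C(C)(C)C | intermediate
11 | [3-methoxy-4-(triisopropylsilyloxy)phenyl]lithium | COc1cc([Li])ccc1O[Si](C(C)C)(C(C)C)C(C)C | intermediate (not isolated)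
12 | methyl (2R,3S,4S)-2-(ArT)-4-(ArT-carbonyl)-3-(TBSO-methyl)tetrahydrofuran-4-carboxylate (aroyl trans to CH2OTBS) | COC(=O)[C@]1(C(=O)c2ccc(O[Si](C(C)C)(C(C)C)C(C)C)c(OC)c2)CO[C@@H](c2ccc(O[Si](C(C)C)(C(C)C)C(C)C)c(OC)c2)[C@@H]1CO[Si](C)(C)C(C)(C)C | intermediate
13 | methyl (2R,3S,4S)-2-(ArT)-4-[(S)-hydroxy(ArT)methyl]-3-(TBSO-methyl)tetrahydrofuran-4-carboxylate | COC(=O)[C@]1([C@@H](O)c2ccc(O[Si](C(C)C)(C(C)C)C(C)C)c(OC)c2)CO[C@@H](c2ccc(O[Si](C(C)C)(C(C)C)C(C)C)c(OC)c2)[C@@H]1CO[Si](C)(C)C(C)(C)C | intermediate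
14 | (2R,3S,4S)-2-(ArT)-4-[(S)-hydroxy(ArT)methyl]-3-(TBSO-methyl)tetrahydrofuran-4-carboxylic acid | OC(=O)[C@]1([C@@H](O)c2ccc(O[Si](C(C)C)(C(C)C)C(C)C)c(OC)c2)CO[C@@H](c2ccc(O[Si](C(C)C)(C(C)C)C(C)C)c(OC)c2)[C@@H]1CO[Si](C)(C)C(C)(C)C | intermediate
15 | spiro-β-lactone of 14 (oxetan-2-one spiro-fused at C4, ring oxygen on C7′, C7′ aryl on the C3 side) | O=C1O[C@@H](c2ccc(O[Si](C(C)C)(C(C)C)C(C)C)c(OC)c2)[C@]12CO[C@@H](c1ccc(O[Si](C(C)C)(C(C)C)C(C)C)c(OC)c1)[C@@H]2CO[Si](C)(C)C(C)(C)C | intermediate (not isolated)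
16 | (2R,3S,4E)-2-(ArT)-4-(ArT-methylidene)-3-(TBSO-methyl)tetrahydrofuran | COc1cc(/C=C2/CO[C@@H](c3ccc(O[Si](C(C)C)(C(C)C)C(C)C)c(OC)c3)[C@@H]2CO[Si](C)(C)C(C)(C)C)ccc1O[Si](C(C)C)(C(C)C)C(C)C | intermediate
17 | [(2R,3S,4E)-2-(ArT)-4-(ArT-methylidene)tetrahydrofuran-3-yl]methanol | COc1cc(/C=C2/CO[C@@H](c3ccc(O[Si](C(C)C)(C(C)C)C(C)C)c(OC)c3)[C@@H]2CO)ccc1O[Si](C(C)C)(C(C)C)C(C)C | intermediate
18 | 4-hydroxybenzoic acid | OC(=O)c1ccc(O)cc1 | starting material
19 | tert-butyldimethylsilyl 4-(tert-butyldimethylsilyloxy)benzoate | CC(C)(C)[Si](C)(C)OC(=O)c1ccc(O[Si](C)(C)C(C)(C)C)cc1 | intermediate (not isolated)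
20 | 4-(tert-butyldimethylsilyloxy)benzoic acid | OC(=O)c1ccc(O[Si](C)(C)C(C)(C)C)cc1 | intermediate
21 | [(2R,3S,4E)-2-(ArT)-4-(ArT-methylidene)tetrahydrofuran-3-yl]methyl 4-(tert-butyldimethylsilyloxy)benzoate | COc1cc(/C=C2/CO[C@@H](c3ccc(O[Si](C(C)C)(C(C)C)C(C)C)c(OC)c3)[C@@H]2COC(=O)c2ccc(O[Si](C)(C)C(C)(C)C)cc2)ccc1O[Si](C(C)C)(C(C)C)C(C)C | intermediate
22 | agastenol, [(2R,3S,4E)-2-(4-hydroxy-3-methoxyphenyl)-4-[(4-hydroxy-3-methoxyphenyl)methylidene]tetrahydrofuran-3-yl]methyl 4-hydroxybenzoate | COc1cc(/C=C2/CO[C@@H](c3ccc(O)c(OC)c3)[C@@H]2COC(=O)c2ccc(O)cc2)ccc1O | target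

Total step count: 14. Longest linear sequence: 12 steps (steps 1, 2, 3, 5, 6, 7, 8, 9, 10, 11, 13, 14) from 4-bromo-2-methoxyphenol; steps 4 and 12 prepare side components.

Steps most likely to fail

1. Step 6. Formaldehyde is a weak nucleophile that polymerises on the Lewis acid. The activated cyclopropane may therefore open to the zwitterion, epimerise at C2 or oligomerise before it is captured, and the oxocarbenium intermediate may be intercepted by the C9 silyl ether oxygen instead of the enolate. Fallback, from 8 back to 16, without formaldehyde: C5 is taken from an ester carbon and the olefin is set thermodynamically. Lewis-acid hydrolysis (Yb(OTf)3, H2O, MeCN) opens 8 at C2 and the γ-hydroxy malonate lactonises to the trans lactone ester F1. Krapcho demethoxycarbonylation (LiCl, wet DMSO, 140 °C) gives the γ-butyrolactone F2. Its lithium enolate (LDA, THF, −78 °C) adds to O-TIPS-vanillin F3 (from vanillin, TIPSCl and imidazole), and dehydration of the aldol (MsCl, Et3N, then DBU) gives the (E)-α-arylidene lactone F4, in which the aryl is anti to the carbonyl and therefore syn to C3. DIBAL-H reduces the lactone to the allylic diol F5, and Mitsunobu cyclodehydration (PPh3, DIAD) closes the ether at the primary allylic carbon, leaving C2 untouched, to give 16.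

2. Step 5. Facial discrimination may be poor on an electron-rich (Z)-1,2-disubstituted alkene, and the cis geometry may leak if carbene transfer becomes stepwise. Fallback, from 5 back to 8: asymmetric induction is replaced by resolution. Diazo transfer to 6 (p-ABSA, Et3N) gives dimethyl diazomalonate F6, and Rh2(esp)2-catalysed cyclopropanation of 5 gives the racemic cis-cyclopropane, that is 8 together with its enantiomer F7. Preparative chromatography on a chiral stationary phase then delivers 8.

3. Step 8. Hydride delivery may not distinguish the C3 side from the C5 side of the zinc chelate, or reduction may run through a competing chelate to the ring oxygen O1; either would erode the E/Z purity that step 10 only transmits. Fallback, from 12 back to 16: the other elimination mode is used for the other epimer. The C7′-epimeric hydroxy ester F8 is separated and cleaved with Me3SnOH to the epimeric hydroxy acid F9. Hydroxyl activation with DMF dimethyl acetal (CHCl3, 60 °C, weakly ionising medium) then eliminates CO2 in the anti sense, which from this epimer also places the aryl syn to C3 and gives 16.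

Further compounds
F1 | step 6 | methyl (2R,3S)-2-(ArT)-5-oxo-3-(TBSO-methyl)tetrahydrofuran-4-carboxylate | COC(=O)C1C(=O)O[C@@H](c2ccc(O[Si](C(C)C)(C(C)C)C(C)C)c(OC)c2)[C@@H]1CO[Si](C)(C)C(C)(C)C
F2 | step 6 | (2R,3S)-2-(ArT)-3-(TBSO-methyl)-5-oxotetrahydrofuran | O=C1O[C@@H](c2ccc(O[Si](C(C)C)(C(C)C)C(C)C)c(OC)c2)[C@H](CO[Si](C)(C)C(C)(C)C)C1
F3 | step 6 | 3-methoxy-4-(triisopropylsilyloxy)benzaldehyde | COc1cc(C=O)ccc1O[Si](C(C)C)(C(C)C)C(C)C
F4 | step 6 | (2R,3S,4E)-2-(ArT)-4-(ArT-methylidene)-3-(TBSO-methyl)-5-oxotetrahydrofuran | O=C1O[C@@H](c2ccc(O[Si](C(C)C)(C(C)C)C(C)C)c(OC)c2)[C@H](CO[Si](C)(C)C(C)(C)C)/C1=C\c1ccc(O[Si](C(C)C)(C(C)C)C(C)C)c(OC)c1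
F5 | step 6 | (2E,3S,4R)-4-(ArT)-2-(ArT-methylidene)-3-(TBSO-methyl)butane-1,4-diol | OC/C(=C/c1ccc(O[Si](C(C)C)(C(C)C)C(C)C)c(OC)c1)[C@@H](CO[Si](C)(C)C(C)(C)C)[C@@H](O)c1ccc(O[Si](C(C)C)(C(C)C)C(C)C)c(OC)c1
F6 | step 5 | dimethyl 2-diazomalonate | COC(=O)C(=[N+]=[N-])C(=O)OC
F7 | step 5 | dimethyl (2R,3R)-2-(ArT)-3-(TBSO-methyl)cyclopropane-1,1-dicarboxylate (enantiomer of 8) | COC(=O)C1(C(=O)OC)[C@@H](c2ccc(O[Si](C(C)C)(C(C)C)C(C)C)c(OC)c2)[C@H]1CO[Si](C)(C)C(C)(C)C
F8 | step 8 | methyl (2R,3S,4S)-2-(ArT)-4-[(R)-hydroxy(ArT)methyl]-3-(TBSO-methyl)tetrahydrofuran-4-carboxylate (C7′ epimer of 13) | COC(=O)[C@]1([C@H](O)c2ccc(O[Si](C(C)C)(C(C)C)C(C)C)c(OC)c2)CO[C@@H](c2ccc(O[Si](C(C)C)(C(C)C)C(C)C)c(OC)c2)[C@@H]1CO[Si](C)(C)C(C)(C)C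
F9 | step 8 | (2R,3S,4S)-2-(ArT)-4-[(R)-hydroxy(ArT)methyl]-3-(TBSO-methyl)tetrahydrofuran-4-carboxylic acid (C7′ epimer of 14) | OC(=O)[C@]1([C@H](O)c2ccc(O[Si](C(C)C)(C(C)C)C(C)C)c(OC)c2)CO[C@@H](c2ccc(O[Si](C(C)C)(C(C)C)C(C)C)c(OC)c2)[C@@H]1CO[Si](C)(C)C(C)(C)C
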